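The route exploits the fact that the three carbons of pyranone ring B between C4a of ring A and O1 (C4, C3 and C2) correspond to an alkyne plus CO. Ring B is therefore cut at C4–C4a, C2–C3 and C2–O1, and one palladium-catalysed carbonylative annulation of an ortho-iodophenol, a silylated arylalkyne and carbon monoxide makes all three bonds and closes the ring; the silyl group stands in for the C3 hydrogen and forces ring C onto C4. The precursor is a pentasubstituted iodophenol whose OH becomes O1 and whose iodine marks C4a, with O8 held as a benzyl ether, prepared by MOM-directed lithiation and iodination.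

Key step: step 7

Assumption: benzyl bromide and carbon monoxide are purchased and are numbered as starting materials. In the iodophenol the OH lies between the C–I and C–OBn carbons, which after annulation places benzyloxy at C8 and the methoxy groups at C5 and C7, as the target requires.

Step 1
Reactants: 1 2-hydroxy-4,6-dimethoxybenzaldehyde
Product: 3 2-(methoxymethoxy)-4,6-dimethoxybenzaldehyde, via sodium phenoxide 2 (not isolated)
Conditions: NaH, DMF, 0 °C; then MOMCl, 0 °C to rt
Reagents that add atoms: chloromethyl methyl ether (MOMCl), COCCl
Why: NaH converts the hydrogen-bonded phenol irreversibly into phenoxide 2, which displaces chloride from the reactive α-chloro ether (Williamson-type O-alkylation); the aldehyde has no α-hydrogen and should be untouched.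

Step 2
Reactants: 3 2-(methoxymethoxy)-4,6-dimethoxybenzaldehyde
Product: 5 2-(methoxymethoxy)-4,6-dimethoxyphenol, via formate ester 4 (not isolated)
Conditions: mCPBA, CH2Cl2, 0 °C to rt; NaHCO3 wash; then K2CO3 (0.2 equiv), MeOH, rt, under N2
Reagents that add atoms: 3-chloroperoxybenzoic acid (mCPBA), OOC(=O)c1cccc(Cl)c1
Why: Baeyer–Villiger oxidation in its Dakin-type form: in the peracid adduct the electron-rich tri-oxygenated aryl group migrates in preference to hydrogen to give formate 4, which carbonate-catalysed methanolysis cleaves to the phenol while the MOM acetal survives.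

Step 3
Reactants: 5 2-(methoxymethoxy)-4,6-dimethoxyphenol; 6 benzyl bromide
Product: 7 2-(benzyloxy)-1,5-dimethoxy-3-(methoxymethoxy)benzene
Conditions: K2CO3, DMF, rt to 50 °C
Reagents that add atoms: none
Why: Williamson ether synthesis: carbonate deprotonates the phenol and the phenoxide displaces bromide from the benzylic halide by SN2; the MOM acetal is stable to base.

Step 4
Reactants: 7 2-(benzyloxy)-1,5-dimethoxy-3-(methoxymethoxy)benzene
Product: 9 2-(benzyloxy)-4-iodo-1,5-dimethoxy-3-(methoxymethoxy)benzene, via aryllithium 8 (not isolated)
Conditions: n-C4H9Li, THF, 0 °C; then I2, THF, −78 °C to rt; Na2S2O3 work-up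
Reagents that add atoms: iodine, II
Why: Directed ortho-metalation: the MOM acetal chelates lithium and, with the methoxy group on the other side, makes the ring hydrogen between them the kinetic site (the only other ring hydrogen lies between two weaker methoxy directors), and aryllithium 8 is then iodinated by I2.

Step 5
Reactants: 9 2-(benzyloxy)-4-iodo-1,5-dimethoxy-3-(methoxymethoxy)benzene
Product: 10 6-(benzyloxy)-2-iodo-3,5-dimethoxyphenol
Conditions: 3 M HCl (aq.), MeOH, 40 °C
Reagents that add atoms: none
Why: Acid-catalysed acetal cleavage with transfer of the methoxymethyl group to methanol; the benzyl and methyl aryl ethers and the aryl iodide should tolerate dilute acid at this temperature.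

Step 6
Reactants: 11 4-ethynyl-1,2-dimethoxybenzene
Product: 13 [(3,4-dimethoxyphenyl)ethynyl]trimethylsilane, via lithium acetylide 12 (not isolated)
Conditions: n-C4H9Li, THF, −78 °C; then Me3SiCl, −78 °C to rt
Reagents that add atoms: chlorotrimethylsilane, C[Si](C)(C)Cl
Why: Acid–base deprotonation of the terminal alkyne C–H followed by silylation of the acetylide at carbon, a standard alkyne C-silylation.

Step 7
Reactants: 10 6-(benzyloxy)-2-iodo-3,5-dimethoxyphenol; 13 [(3,4-dimethoxyphenyl)ethynyl]trimethylsilane; 14 carbon monoxide
Product: 15 8-(benzyloxy)-4-(3,4-dimethoxyphenyl)-5,7-dimethoxy-3-(trimethylsilyl)-2H-chromen-2-one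
Conditions: 13 (3 equiv), CO (1 atm, balloon), Pd(OAc)2 (5 mol %), pyridine (2 equiv), Bu4NCl (1 equiv), DMF, 120 °C
Reagents that add atoms: none
Why: Pd(OAc)2 is reduced in the flask to zerovalent palladium, which inserts into the C–I bond of 10 (future C4a); the arylpalladium iodide adds syn across alkyne 13 with ring A going to the aryl-bearing carbon (C4) and palladium to the silyl-bearing carbon (C3), CO 14 then inserts into the vinyl–palladium bond to give the acyl carbon C2, and the adjacent C8a oxygen displaces palladium from it, returning the zerovalent catalyst. The closest known reaction type is the Larock carbonylative annulation of ortho-iodophenols with internal alkynes to 3,4-disubstituted coumarins, in which a silyl substituent ends up at C3. Ring B, the only ring formed, closes through the O1–C2 bond by attack of the phenoxide on the acylpalladium carbon, a 6-exo-trig acyl substitution (equivalently C–O reductive elimination from a seven-membered palladacycle), made possible by the cis relationship that syn carbopalladation sets between ring A and the acyl group. No stereocentre is created, so no element of stereocontrol is needed. The step needs alkyne insertion to precede CO insertion and to occur in one orientation: the bulky Me3Si group prefers the carbon attached to the long C–Pd bond and so places ring C on C4, while pyridine, the high temperature and only 1 atm of CO keep direct carbonylation of the arylpalladium (which would lead to ester or chromone-type products) slower than carbopalladation of the excess alkyne. The free OH next to iodine is the internal nucleophile, and the benzyl ether on O8 keeps the second oxygen from chelating palladium or competing.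

Step 8
Reactants: 15 8-(benzyloxy)-4-(3,4-dimethoxyphenyl)-5,7-dimethoxy-3-(trimethylsilyl)-2H-chromen-2-one
Product: 16 8-(benzyloxy)-4-(3,4-dimethoxyphenyl)-5,7-dimethoxy-2H-chromen-2-one
Conditions: Bu4NF (1 M in wet THF), THF, 0 °C to rt; NH4Cl work-up
Reagents that add atoms: none
Why: Fluoride-induced protodesilylation: fluoride attacks silicon, the strong Si–F bond drives cleavage of the C3–Si bond, whose carbanion character is stabilised by the adjacent lactone carbonyl, and water in the reagent protonates C3.

Step 9
Reactants: 16 8-(benzyloxy)-4-(3,4-dimethoxyphenyl)-5,7-dimethoxy-2H-chromen-2-one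
Product: 17 8-hydroxy-4-(3,4-dimethoxyphenyl)-5,7-dimethoxy-2H-chromen-2-one (8-hydroxy-5,7,3',4'-tetramethoxy-4-phenylcoumarin)
Conditions: H2 (1 atm), 10% Pd/C, EtOAc–MeOH, rt
Reagents that add atoms: none
Why: Catalytic hydrogenolysis of the benzylic C–O bond; the aryl methyl ethers and the lactone are inert, and the conjugated, aryl-shielded C3=C4 bond should be reduced much more slowly, so the reaction is stopped at full debenzylation.

Compound list
1 | 2-hydroxy-4,6-dimethoxybenzaldehyde | COc1cc(O)c(C=O)c(OC)c1 | starting material
2 | sodium 2-formyl-3,5-dimethoxyphenolate | COc1cc([O-])c(C=O)c(OC)c1.[Na+] | intermediate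
3 | 2-(methoxymethoxy)-4,6-dimethoxybenzaldehyde | COCOc1cc(OC)cc(OC)c1C=O | intermediate
4 | 2-(methoxymethoxy)-4,6-dimethoxyphenyl formate | COCOc1cc(OC)cc(OC)c1OC=O | intermediate
5 | 2-(methoxymethoxy)-4,6-dimethoxyphenol | COCOc1cc(OC)cc(OC)c1O | intermediate
6 | benzyl bromide | BrCc1ccccc1 | starting material
7 | 2-(benzyloxy)-1,5-dimethoxy-3-(methoxymethoxy)benzene | COCOc1cc(OC)cc(OC)c1OCc1ccccc1 | intermediate
8 | [3-(benzyloxy)-4,6-dimethoxy-2-(methoxymethoxy)phenyl]lithium | [Li]c1c(OC)cc(OC)c(OCc2ccccc2)c1OCOC | intermediate
9 | 2-(benzyloxy)-4-iodo-1,5-dimethoxy-3-(methoxymethoxy)benzene | COCOc1c(I)c(OC)cc(OC)c1OCc1ccccc1 | intermediate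
10 | 6-(benzyloxy)-2-iodo-3,5-dimethoxyphenol | Oc1c(I)c(OC)cc(OC)c1OCc1ccccc1 | intermediate
11 | 4-ethynyl-1,2-dimethoxybenzene | COc1ccc(C#C)cc1OC | starting material
12 | lithium (3,4-dimethoxyphenyl)acetylide | [Li]C#Cc1ccc(OC)c(OC)c1 | intermediate
13 | [(3,4-dimethoxyphenyl)ethynyl]trimethylsilane | COc1ccc(C#C[Si](C)(C)C)cc1OC | intermediate
14 | carbon monoxide | [C-]#[O+] | starting material
15 | 8-(benzyloxy)-4-(3,4-dimethoxyphenyl)-5,7-dimethoxy-3-(trimethylsilyl)-2H-chromen-2-one | COc1ccc(-c2c([Si](C)(C)C)c(=O)oc3c(OCc4ccccc4)c(OC)cc(OC)c23)cc1OC | intermediate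
16 | 8-(benzyloxy)-4-(3,4-dimethoxyphenyl)-5,7-dimethoxy-2H-chromen-2-one | COc1ccc(-c2cc(=O)oc3c(OCc4ccccc4)c(OC)cc(OC)c23)cc1OC | intermediate
17 | 8-hydroxy-4-(3,4-dimethoxyphenyl)-5,7-dimethoxy-2H-chromen-2-one | COc1ccc(-c2cc(=O)oc3c(O)c(OC)cc(OC)c23)cc1OC | target

Total step count: 9. Longest linear sequence: 8 steps (steps 1–5 and 7–9, from 1 to 17); the alkyne branch adds one step (step 6).

Steps most likely to fail

Step 7 (carbonylative annulation). The arylpalladium formed from 10 carries substituents on both sides of the metal and is electron-rich, so alkyne insertion may be slow. CO insertion into the aryl–palladium bond, reduction of the C–I bond or loss of the silyl group from the alkyne could then take over. The fallback builds ring B by a Pechmann condensation instead. It sets out from 7: HCl in MeOH removes the MOM group to give 2-(benzyloxy)-3,5-dimethoxyphenol F1, whose only free position ortho to OH is the future C4a. Condensation of F1 with purchased ethyl 3-(3,4-dimethoxyphenyl)-3-oxopropanoate (CCOC(=O)CC(=O)c1ccc(OC)c(OC)c1) under a mild Lewis acid (InCl3, toluene, 80 °C) should give the 4-arylcoumarin by ring alkylation at that position and lactonisation. The fallback comes back to the route at 16, making steps 4 to 8 unnecessary; partial loss of the benzyl group under the acid would only anticipate step 9.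

Step 4 (lithiation and iodination). The base may deprotonate the benzylic CH2 of the benzyl ether, which would trigger a Wittig-type rearrangement, instead of the ring position. The fallback postpones benzylation until after the organolithium chemistry. It sets out from 5: i-Pr3SiOTf and 2,6-lutidine in CH2Cl2 should give triisopropyl[2-(methoxymethoxy)-4,6-dimethoxyphenoxy]silane F2, which has no benzylic hydrogens. Treatment with n-C4H9Li in THF should give [4,6-dimethoxy-2-(methoxymethoxy)-3-(triisopropylsilyloxy)phenyl]lithium F3, which I2 converts into [3-iodo-4,6-dimethoxy-2-(methoxymethoxy)phenoxy]triisopropylsilane F4. Bu4NF in THF then frees 3-iodo-4,6-dimethoxy-2-(methoxymethoxy)phenol F5, and benzylation with 6 and K2CO3 in DMF comes back to the route at 9.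

Step 9 (hydrogenolysis). The C3=C4 bond of the coumarin may be saturated along with the benzyl ether, or the catalyst may be slowed by traces of ammonium salt from step 8. The fallback inverts the last two operations so that the silyl group protects the alkene. It sets out from 15: hydrogenolysis (H2, 10% Pd/C, EtOAc–MeOH) while C3 still carries Me3Si, which makes C3=C4 tetrasubstituted and hindered, should give 4-(3,4-dimethoxyphenyl)-8-hydroxy-5,7-dimethoxy-3-(trimethylsilyl)-2H-chromen-2-one F6. Bu4NF in THF then removes the silyl group and the fallback comes back to the route at 17.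

Further compounds
F1 | step 7 | 2-(benzyloxy)-3,5-dimethoxyphenol | Oc1cc(OC)cc(OC)c1OCc1ccccc1
F2 | step 4 | triisopropyl[2-(methoxymethoxy)-4,6-dimethoxyphenoxy]silane | COCOc1cc(OC)cc(OC)c1O[Si](C(C)C)(C(C)C)C(C)C
F3 | step 4 | [4,6-dimethoxy-2-(methoxymethoxy)-3-(triisopropylsilyloxy)phenyl]lithium | [Li]c1c(OC)cc(OC)c(O[Si](C(C)C)(C(C)C)C(C)C)c1OCOC
F4 | step 4 | [3-iodo-4,6-dimethoxy-2-(methoxymethoxy)phenoxy]triisopropylsilane | COCOc1c(I)c(OC)cc(OC)c1O[Si](C(C)C)(C(C)C)C(C)C
F5 | step 4 | 3-iodo-4,6-dimethoxy-2-(methoxymethoxy)phenol | COCOc1c(I)c(OC)cc(OC)c1O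
F6 | step 9 | 4-(3,4-dimethoxyphenyl)-8-hydroxy-5,7-dimethoxy-3-(trimethylsilyl)-2H-chromen-2-one | COc1ccc(-c2c([Si](C)(C)C)c(=O)oc3c(O)c(OC)cc(OC)c23)cc1OC
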